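## Analysis of the target

The target 23 is a germacranolide. A ten-membered carbocycle (C1–C10) is fused through C6 and C7 to a butenolide (ring oxygen on C6, C7=C11, carbonyl C12), and C11 carries an acetoxymethyl group (C13). The carbocycle bears a ketone at C1, a tertiary acetate and the C14 methyl at C10, a trisubstituted trans-epoxide at C4–C5 with the C15 methyl on C4, and an angelate at C8; eight of the fifteen skeletal carbons are oxygenated. There are five stereocentres, 4R,5R,6S,8S,10R. In the flat germacrane drawing these are a 4α,5β-epoxide, 6α-O, 8α-O and 10α-OAc/10β-CH3. C4, C5 and C6 are contiguous, C8 is insulated from C6 by the sp2 carbon C7, and C10 lies across the ring, so no ring fusion relays configuration to C8 or C10. Sensitive groups are the angelate (Z to E isomerisation), the γ-hydrogen at C6 of the butenolide (epimerisable through the 2-oxidofuran), the allylic acetate at C13, the tertiary α-acetoxy ketone, and an epoxide in a medium ring that invites transannular opening. The synthesis is hard because a ten-membered ring must be made and then oxidised at scattered positions without neighbouring stereocentres to steer C8 and C10. The strategy rests on one observation: with a C5–C10 bond drawn in, the ring with oxygen at C6, methyl groups at C4 and C10 and the lactone carbons C11–C13 is the eudesmanolide skeleton of α-santonin (1), which already has C6 in the required configuration.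

## Retrosynthetic reasoning

**C8–O acyl bond (23 ⇒ 20 + 21).** The angelate is removed first in the backward sense because it is the most fragile group: it would not survive hydrogen transfer, osmylation or irradiation unchanged. The forward reaction must acylate a hindered secondary allylic alcohol with retention at C8 and without Z to E isomerisation of the acid 21.

**C13–O and C8–O around the butenolide (20 ⇒ 19 ⇒ 18 ⇒ 17).** The pattern C13(O)–C11=C7–C8(O) is a 2-ene-1,4-diol derivative, so it is traced to the vinyl epoxide 19 by a 1,4-addition of acetic acid, and 19 to the cross-conjugated diene 18. The cut is made here because a finished butenolide cannot be oxidised at C8 selectively: its own γ-position C6 is the more activated site. Letting the C7=C11 bond appear in the same event that reveals the C8 hydroxyl avoids any oxidant acting on a butenolide, and it delivers the two oxygens already differentiated (acetate on C13, free hydroxyl on C8). Diene 18 comes from the allylic acetate 17 by 1,4-elimination. The forward reactions must eliminate towards C8 and not C6, and must epoxidise the α-face of C7=C8.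

**C13 and C11 oxygenation (17 ⇒ 16 ⇒ 15 ⇒ 14).** C13 is a methyl group in 1, and the only practical way to oxidise it is through the exocyclic C11=C13 olefin. Dihydroxylation of 14 gives 15, acetylation of the primary hydroxyl gives 16, and dehydration towards C7 gives 17.

**Ring oxygenation (14 ⇒ 13 ⇒ 12 ⇒ 11 ⇒ 10).** The epoxide C–O bonds and the C1/C10 ketol are both traced to the two ring olefins of 10. The order follows intrinsic reactivity: C1=C10 is the more electron-rich olefin, so it is dihydroxylated first (11), oxidised to the ketol (12) and acetylated (13). Only then is C4=C5 epoxidised (14), at a point where neither a free hydroxyl nor a 1,5-diene is left to open the epoxide across the ring. The forward steps must distinguish three olefins and must attack the outer faces to set C10, C4 and C5.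

**Lactone unsaturation (10 ⇒ 9 ⇒ 8).** The C11=C13 bond comes from the saturated lactone 8 through the selenide 9. This is the only operation that needs a strong base, so it is placed before any ketone, ester or epoxide exists.

**Key disconnection (8 ⇒ 7 ⇒ 6).** Reinstating the C5–C10 bond turns the ten-membered triene 7 into the trans-fused decalin diene 6. This bond is chosen because its cleavage places the two trisubstituted olefins exactly where the ketol and the epoxide are needed and leaves C6, C7 and the lactone untouched. What is gained is a ring formation with no macrocyclisation at all. The forward reaction must open the ring photochemically, keep the labile triene cold and saturate only C2=C3.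

**Ring A adjustment (6 ⇒ 5 ⇒ 4 ⇒ 2 ⇒ 1).** The diene 6 is obtained by removing the C3 oxygen from the dienyl triflate 5, which comes from the trans-fused enone 4. Enone 4 is reached from 1 by saturation to 2, which fixes the trans ring fusion, and reintroduction of the C1=C2 olefin. These are short, dependable operations, so the precursor of the key step is reached in four steps.

## Alternatives that were turned down

**Alternative 1: epoxide-forming fragment union.**
- Disconnection: the C3–C4 bond and the O–C5 bond of the epoxide. This divides the skeleton into the Grignard reagent A2 (C8 to C3, with the protected C10 carbinol and C1 ketal) and the α-chloro methyl ketone A3 (C15, C4–C7 and C11–C13).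
- Forward key step: A2 adds to the C4 carbonyl of A3 with the C=O and C–Cl dipoles opposed (Cornforth model). The tertiary alkoxide then displaces chloride at C5 with inversion and gives the trans-epoxide A1 in one operation.
- For: it is convergent and sets both epoxide stereocentres by a well-understood acyclic model. Every oxygen of 23 arrives with the fragments, so no late oxidation at C8 or C13 is needed. On that point it is stronger than the chosen route, whose weakest part is exactly that oxidation.
- Against: A1 is still an open chain. The ten-membered ring must be closed afterwards at C7–C8, a strained closure that creates C8 without obvious control. A3 has an epimerisable α-chloro ketone next to a β-silyloxy group, and the Grignard reagent can enolise it or attack the ester. Five protecting groups must later be removed beside an epoxide, and both fragments need multi-step asymmetric synthesis.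
- Comparison: two fragment syntheses, coupling, macrocyclisation and deprotection make it longer, and the ring-closure risk is not reduced. The chosen route offers a ring made by a unimolecular step and takes all fifteen carbons and C6 from 1.

**Alternative 2: chromium-mediated macrocyclisation with lactone closure.**
- Disconnection: C5–C6 together with the lactone O–C12 acyl bond. The precursor A5 is an acyclic (E)-alkenyl iodide at C5 whose C6 aldehyde sits on a tetrasubstituted acrylate with the methyl ester cis to it.
- Forward key step: CrCl2 with catalytic NiCl2 turns the C–I bond into a trivalent alkenylchromium species that adds to the aldehyde. The chromium alkoxide at C6 then acylates on the cis ester, closing the ten-membered ring and the butenolide to give A4.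
- For: A4 lacks only the epoxide oxygen, so one peracid step finishes the synthesis, and all three esters are already in place. In step economy after ring formation it is clearly stronger than the chosen route, and its final epoxidation rests on the same conformational argument.
- Against: C6, the stereocentre that 1 supplies for nothing, must be created during the macrocyclisation under remote induction from C8 across the sp2 carbon C7. Closing a ten-membered ring onto an E-trisubstituted olefin needs high dilution and a large excess of divalent chromium. The acrylate-activated allylic acetate at C13 and the C–I bond can be reduced by the same reagent. A5 needs an asymmetric synthesis of the tertiary α-acetoxy ketone, the C8 carbinol and a tetrasubstituted olefin of defined geometry, with the angelate carried through all of it.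
- Comparison: if A5 were in hand and the C6 selectivity were favourable, this route would be the shorter one. The chosen route gives certainty about ring formation and about C6 in its place.

**Alternative 3: sigmatropic ring contraction.**
- Disconnection: C6–C7, with the O–C13 bond re-formed. The carbocycle is expanded backwards to the thirteen-membered cyclic ether A7, whose C6 carries a tributylstannyl group and whose ether oxygen is allylic (O–C13–C11=C7).
- Forward key step: n-BuLi exchanges tin for lithium at C6. The α-alkoxy carbanion undergoes a [2,3] Wittig–Still shift that forms C6–C7, breaks O–C13 and contracts the ring to give the carbinol A6.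
- For: a thirteen-membered ether is far easier to close than a ten-membered carbocycle, and the concerted step sets C6 and C7 together. In reliability of ring formation it is comparable to the chosen route, and it is stronger in that the C8 oxygen is present from the start.
- Against: A6 is at a low oxidation level on the lactone side. C12 must be oxidised and lactonised, and the exocyclic C11=C13 olefin must be moved into C7=C11 with a new oxygen at C13. That is the same awkward allylic transposition as in the chosen route, and it destroys the C7 stereocentre the key step has just made. A configurationally defined α-alkoxystannane is needed, and the facial course at C7 depends on the fold of a macrocyclic transition state. Epoxidation, ketal hydrolysis, tertiary acetylation, ether cleavage and angeloylation still follow.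
- Comparison: it is longer than alternative 2 and carries a late-stage burden similar to the chosen route, while the whole skeleton has to be built from small pieces. The chosen route offers the skeleton and C6 from 1.

Key step: step 5

## Remarks before the steps

- Eudesmane/germacrane numbering is used throughout: C1–C10 ring, C11–C13 lactone carbons, C14 on C10, C15 on C4. The descriptors α and β refer to the conventional flat drawing.
- Assumption on the chemistry: the ten-membered lactones 8–18 are taken to react from the decalin-like fold with C14 and C15 on the β-face, as is usual for 12,6α-germacranolides. The facial selectivities of steps 8, 11 and 16 are argued on that basis.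

## Route

Step 1
Reactants: 1 α-santonin
Product: 2 4α-methyl-3-oxo-5αH-eudesman-12,6α-olide (trans-fused tetrahydro-α-santonin)
Conditions: H2 (1 atm), 10% Pd/C, EtOAc, rt
Reagents that add atoms: none
Why: Heterogeneous hydrogenation of the cross-conjugated dienone; hydrogen should add to the α-face, anti to the angular C14 methyl, which sets the trans ring fusion (5α-H). The C4 configuration (equatorial epimer drawn) is of no consequence because C4 becomes sp2 in step 3.

Step 2
Reactants: 2 4α-methyl-3-oxo-5αH-eudesman-12,6α-olide
Product: 4 4α-methyl-3-oxo-5αH-eudesm-1-en-12,6α-olide, via 3-trimethylsilyloxy-eudesm-2-ene silyl enol ether 3 (not isolated)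
Conditions: LiN(iPr)2, TMSCl, THF, −78 °C; then Pd(OAc)2, MeCN, rt
Reagents that add atoms: none
Why: Kinetic deprotonation should occur at the C2 methylene (the ketone is far more acidic than the lactone, and C4 is tertiary), and Saegusa–Ito oxidation of the silyl enol ether gives the Δ1-enone. No stereocentre is created.

Step 3
Reactants: 4 4α-methyl-3-oxo-5αH-eudesm-1-en-12,6α-olide
Product: 5 3-(trifluoromethanesulfonyloxy)-5αH-eudesma-1,3-dien-12,6α-olide
Conditions: KN(SiMe3)2, THF, −78 °C; PhNTf2, −78 → 0 °C
Reagents that add atoms: N-phenylbis(trifluoromethanesulfonimide), O=S(=O)(N(c1ccccc1)S(=O)(=O)C(F)(F)F)C(F)(F)F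
Why: The enone has no γ-hydrogen (C10 is quaternary), so the base removes the α′-proton at C4 and the cross-conjugated dienolate is trapped on oxygen (enol triflate formation). The less acidic lactone α-hydrogen is left alone with one equivalent of base.

Step 4
Reactants: 5 3-(trifluoromethanesulfonyloxy)-5αH-eudesma-1,3-dien-12,6α-olide
Product: 6 5αH-eudesma-1,3-dien-12,6α-olide (trans-fused homoannular diene)
Conditions: Pd(PPh3)4 (cat.), HCO2H, Et3N, DMF, 60 °C
Reagents that add atoms: none
Why: Zerovalent palladium inserts into the C3–O bond, formate delivers hydride with loss of CO2, and reductive elimination gives the diene (palladium-catalysed formate reduction of an enol triflate). No stereocentre is touched.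

Step 5
Reactants: 6 5αH-eudesma-1,3-dien-12,6α-olide
Product: 8 (11S)-germacra-1(10)E,4E-dien-12,6α-olide, via (1(10)E,2Z,4E)-germacra-1(10),2,4-trien-12,6α-olide 7 (not isolated)
Conditions: hν (254 nm, quartz), degassed MeOH, −30 °C; then KO2CN=NCO2K, AcOH, −30 → −15 °C
Reagents that add atoms: none
Why: Excitation of the cisoid homoannular diene of 6 triggers a conrotatory 6π electrocyclic ring opening in which the C5–C10 σ bond breaks and no σ bond forms; the closest known reaction type is the photochemical opening of ring-fused cyclohexa-1,3-dienes to cyclic hexatrienes. The ten-membered ring is not closed by bond formation but released from the decalin by scission of the shared bond, so the strain and entropy of a macrocyclisation play no part. No stereocentre is created; orbital symmetry fixes the new olefin geometries, because conrotation of a trans-fused diene turns both ring residues (C6 on C5, C9 on C10) outwards and gives the 1(10)E,2Z,4E-triene 7, while C6, C7 and C11 are spectators. Three selectivities are needed: ring opening rather than secondary photochemistry of 7 (irradiation stops at the photostationary state and unchanged 6 is recycled), no thermal disrotatory reclosure of 7 (everything stays at or below −15 °C), and reduction of the central olefin only. Diimide should secure the last one, since it transfers hydrogen fastest to the strained cis-disubstituted C2=C3 bond and leaves the trisubstituted olefins alone; once C2–C3 is saturated the hexatriene is gone and 8 is stable at room temperature.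

Step 6
Reactants: 8 (11S)-germacra-1(10)E,4E-dien-12,6α-olide
Product: 9 11β-methyl-11α-(phenylselanyl)germacra-1(10)E,4E-dien-12,6α-olide
Conditions: LiN(iPr)2, THF, −78 °C; PhSeSePh, HMPA, −78 → −20 °C
Reagents that add atoms: diphenyl diselenide, c1ccc(cc1)[Se][Se]c1ccccc1
Why: α-Selenenylation of the lactone enolate; the diselenide is not electrophilic towards the two ring olefins. Selenium should enter on the α-face, anti to C8; the C11 stereocentre disappears in step 7.

Step 7
Reactants: 9 11β-methyl-11α-(phenylselanyl)germacra-1(10)E,4E-dien-12,6α-olide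
Product: 10 germacra-1(10)E,4E,11(13)-trien-12,6α-olide (α-methylene lactone)
Conditions: 30% H2O2, pyridine, CH2Cl2, 0 °C → rt
Reagents that add atoms: none
Why: Selenoxide syn-elimination, which in trans-fused α-methyl α-seleno γ-lactones runs towards the methyl group and gives the exocyclic olefin. Pyridine buffering and low temperature guard against acid-induced transannular cyclisation and Cope rearrangement of the 1,5-diene.

Step 8
Reactants: 10 germacra-1(10)E,4E,11(13)-trien-12,6α-olide
Product: 11 1β,10α-dihydroxygermacra-4E,11(13)-dien-12,6α-olide
Conditions: OsO4 (cat.), NMO (1.05 equiv), acetone/H2O, 0 °C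
Reagents that add atoms: N-methylmorpholine N-oxide, C[N+]1([O-])CCOCC1 (oxygen relayed by OsO4, O=[Os](=O)(=O)=O); water, O
Why: Catalytic osmylation should select the strained, most electron-rich C1=C10 olefin, since C4=C5 is deactivated by the allylic lactone oxygen and C11=C13 by conjugation. Syn addition from the outer face gives the 1β,10α-diol and sets C10 (R).

Step 9
Reactants: 11 1β,10α-dihydroxygermacra-4E,11(13)-dien-12,6α-olide
Product: 12 10α-hydroxy-1-oxogermacra-4E,11(13)-dien-12,6α-olide
Conditions: IBX, DMSO, rt
Reagents that add atoms: none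
Why: IBX oxidises the secondary hydroxyl of a 1,2-diol to the α-ketol without glycol cleavage; the tertiary hydroxyl cannot be oxidised.

Step 10
Reactants: 12 10α-hydroxy-1-oxogermacra-4E,11(13)-dien-12,6α-olide
Product: 13 10α-acetoxy-1-oxogermacra-4E,11(13)-dien-12,6α-olide
Conditions: Ac2O, DMAP, Et3N, CH2Cl2, rt
Reagents that add atoms: acetic anhydride, CC(=O)OC(C)=O
Why: DMAP-catalysed acetylation of the only hydroxyl, a hindered tertiary α-ketol; the mild base should not provoke an α-ketol rearrangement.

Step 11
Reactants: 13 10α-acetoxy-1-oxogermacra-4E,11(13)-dien-12,6α-olide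
Product: 14 10α-acetoxy-4α,5β-epoxy-1-oxogermacr-11(13)-en-12,6α-olide
Conditions: mCPBA, NaHCO3, CH2Cl2, 0 °C
Reagents that add atoms: 3-chloroperbenzoic acid, OOC(=O)c1cccc(Cl)c1
Why: Prilezhaev epoxidation of the only nucleophilic olefin; the α-methylene lactone is inert to peracid. A(1,3) strain holds H6 in the plane of C4=C5 and the ring blocks the face on the C7 side, so the peracid should attack syn to the lactone oxygen and give the 4R,5R-epoxide.

Step 12
Reactants: 14 10α-acetoxy-4α,5β-epoxy-1-oxogermacr-11(13)-en-12,6α-olide
Product: 15 10α-acetoxy-4α,5β-epoxy-11α,13-dihydroxy-1-oxogermacran-12,6α-olide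
Conditions: OsO4 (cat.), NMO, acetone/H2O, rt
Reagents that add atoms: N-methylmorpholine N-oxide, C[N+]1([O-])CCOCC1 (oxygen relayed by OsO4, O=[Os](=O)(=O)=O); water, O
Why: Catalytic osmylation of the only olefin left, the conjugated exocyclic methylene. Attack on the α-face, anti to C8, puts the tertiary hydroxyl cis to H7; this stereocentre is temporary.

Step 13
Reactants: 15 10α-acetoxy-4α,5β-epoxy-11α,13-dihydroxy-1-oxogermacran-12,6α-olide
Product: 16 10α,13-diacetoxy-4α,5β-epoxy-11α-hydroxy-1-oxogermacran-12,6α-olide
Conditions: Ac2O, pyridine, CH2Cl2, 0 °C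
Reagents that add atoms: acetic anhydride, CC(=O)OC(C)=O
Why: Selective acetylation of the primary alcohol; the tertiary α-hydroxy lactone hydroxyl does not react without a stronger catalyst.

Step 14
Reactants: 16 10α,13-diacetoxy-4α,5β-epoxy-11α-hydroxy-1-oxogermacran-12,6α-olide
Product: 17 10α,13-diacetoxy-4α,5β-epoxy-1-oxogermacr-7(11)-en-12,6α-olide
Conditions: Burgess reagent (MeO2CN–SO2–NEt3 inner salt), benzene, 50 °C
Reagents that add atoms: none
Why: Burgess dehydration is a syn elimination through the sulfamate ester; it should take the cis hydrogen at C7 and give the tetrasubstituted conjugated butenolide (Zaitsev) rather than the enol acetate towards C13.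

Step 15
Reactants: 17 10α,13-diacetoxy-4α,5β-epoxy-1-oxogermacr-7(11)-en-12,6α-olide
Product: 18 10α-acetoxy-4α,5β-epoxy-1-oxogermacra-7Z,11(13)-dien-12,6α-olide
Conditions: Pd(PPh3)4 (cat.), Et3N, THF, 60 °C
Reagents that add atoms: none
Why: Zerovalent palladium ionises the allylic acetate to a π-allyl complex (C13–C11–C7), which loses a β-hydrogen (palladium-catalysed 1,4-elimination of an allylic acetate to a 1,3-diene). C8 offers a syn hydrogen on either face whereas C6 has only one, so elimination should run towards C8; the unactivated 4,5-epoxide is not ionised.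

Step 16
Reactants: 18 10α-acetoxy-4α,5β-epoxy-1-oxogermacra-7Z,11(13)-dien-12,6α-olide
Product: 19 10α-acetoxy-4α,5β:7α,8α-diepoxy-1-oxogermacr-11(13)-en-12,6α-olide
Conditions: DMDO, acetone, −20 °C
Reagents that add atoms: dimethyldioxirane, CC1(C)OO1
Why: Neutral epoxidation of the trisubstituted, more electron-rich C7=C8 bond; the acrylate-type C11=C13 bond is inert. Attack is expected on the α-face, anti to the pseudo-axial C14 methyl on C10 in the decalin-like fold, which sets C8.

Step 17
Reactants: 19 10α-acetoxy-4α,5β:7α,8α-diepoxy-1-oxogermacr-11(13)-en-12,6α-olide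
Product: 20 10α,13-diacetoxy-4α,5β-epoxy-8α-hydroxy-1-oxogermacr-7(11)-en-12,6α-olide
Conditions: Pd(PPh3)4 (cat.), AcOH, THF, 0 °C
Reagents that add atoms: acetic acid, CC(=O)O
Why: Zerovalent palladium opens the vinyl epoxide to a π-allyl complex with an alkoxide at C8, and acetate attacks the unhindered C13 terminus (palladium-catalysed 1,4-addition of a carboxylic acid to a vinyl epoxide). The C8–O bond is not broken, so the 8α configuration is kept and the butenolide forms in the same event.

Step 18
Reactants: 20 10α,13-diacetoxy-4α,5β-epoxy-8α-hydroxy-1-oxogermacr-7(11)-en-12,6α-olide; 21 angelic acid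
Product: 23 10α,13-diacetoxy-8α-angeloyloxy-4α,5β-epoxy-1-oxogermacr-7(11)-en-12,6α-olide (target), via angelic 2,4,6-trichlorobenzoic anhydride 22 (not isolated)
Conditions: 21, 2,4,6-Cl3C6H2COCl, Et3N, toluene, rt; then 20, toluene, 80 °C
Reagents that add atoms: angelic acid (21), C/C=C(/C)C(=O)O
Why: Yamaguchi-type esterification with the pre-formed mixed anhydride, run without a nucleophilic catalyst so that the Z-enoate is not isomerised to the tiglate. Acylation on oxygen retains C8, and any transannular 1,8-hemiketal of 20 should drain through the open hydroxy ketone.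

## Compound list

1 | α-santonin | C[C@H]1[C@@H]2CC[C@]3(C=CC(=O)C(=C3[C@H]2OC1=O)C)C | starting material
2 | 4α-methyl-3-oxo-5αH-eudesman-12,6α-olide (trans-fused) | C[C@H]1[C@@H]2CC[C@]3(CCC(=O)[C@@H](C)[C@@H]3[C@H]2OC1=O)C | intermediate
3 | 3-trimethylsilyloxy-5αH-eudesm-2-en-12,6α-olide (not isolated) | C[C@H]1[C@@H]2CC[C@]3(CC=C(O[Si](C)(C)C)[C@@H](C)[C@@H]3[C@H]2OC1=O)C | intermediate
4 | 4α-methyl-3-oxo-5αH-eudesm-1-en-12,6α-olide | C[C@H]1[C@@H]2CC[C@]3(C=CC(=O)[C@@H](C)[C@@H]3[C@H]2OC1=O)C | intermediate
5 | 3-(trifluoromethanesulfonyloxy)-5αH-eudesma-1,3-dien-12,6α-olide | C[C@H]1[C@@H]2CC[C@]3(C=CC(OS(=O)(=O)C(F)(F)F)=C(C)[C@@H]3[C@H]2OC1=O)C | intermediate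
6 | 5αH-eudesma-1,3-dien-12,6α-olide (precursor of the key step) | C[C@H]1[C@@H]2CC[C@]3(C=CC=C(C)[C@@H]3[C@H]2OC1=O)C | intermediate
7 | (1(10)E,2Z,4E)-germacra-1(10),2,4-trien-12,6α-olide (not isolated) | C[C@H]1[C@@H]2CC/C(C)=C/C=C\C(C)=C\[C@H]2OC1=O | intermediate
8 | (11S)-germacra-1(10)E,4E-dien-12,6α-olide | C[C@H]1[C@@H]2CC/C(C)=C/CC/C(C)=C/[C@H]2OC1=O | intermediate
9 | 11β-methyl-11α-(phenylselanyl)germacra-1(10)E,4E-dien-12,6α-olide | C[C@]1([Se]c3ccccc3)[C@@H]2CC/C(C)=C/CC/C(C)=C/[C@H]2OC1=O | intermediate
10 | germacra-1(10)E,4E,11(13)-trien-12,6α-olide | C=C1[C@@H]2CC/C(C)=C/CC/C(C)=C/[C@H]2OC1=O | intermediate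
11 | 1β,10α-dihydroxygermacra-4E,11(13)-dien-12,6α-olide | C=C1[C@@H]2CC[C@@](C)(O)[C@H](O)CC/C(C)=C/[C@H]2OC1=O | intermediate
12 | 10α-hydroxy-1-oxogermacra-4E,11(13)-dien-12,6α-olide | C=C1[C@@H]2CC[C@@](C)(O)C(=O)CC/C(C)=C/[C@H]2OC1=O | intermediate
13 | 10α-acetoxy-1-oxogermacra-4E,11(13)-dien-12,6α-olide | C=C1[C@@H]2CC[C@@](C)(OC(C)=O)C(=O)CC/C(C)=C/[C@H]2OC1=O | intermediate
14 | 10α-acetoxy-4α,5β-epoxy-1-oxogermacr-11(13)-en-12,6α-olide | C=C1[C@@H]2CC[C@@](C)(OC(C)=O)C(=O)CC[C@@]3(C)O[C@@H]3[C@H]2OC1=O | intermediate
15 | 10α-acetoxy-4α,5β-epoxy-11α,13-dihydroxy-1-oxogermacran-12,6α-olide | OC[C@]1(O)[C@@H]2CC[C@@](C)(OC(C)=O)C(=O)CC[C@@]3(C)O[C@@H]3[C@H]2OC1=O | intermediate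
16 | 10α,13-diacetoxy-4α,5β-epoxy-11α-hydroxy-1-oxogermacran-12,6α-olide | CC(=O)OC[C@]1(O)[C@@H]2CC[C@@](C)(OC(C)=O)C(=O)CC[C@@]3(C)O[C@@H]3[C@H]2OC1=O | intermediate
17 | 10α,13-diacetoxy-4α,5β-epoxy-1-oxogermacr-7(11)-en-12,6α-olide | CC(=O)OCC1=C2CC[C@@](C)(OC(C)=O)C(=O)CC[C@@]3(C)O[C@@H]3[C@H]2OC1=O | intermediate
18 | 10α-acetoxy-4α,5β-epoxy-1-oxogermacra-7Z,11(13)-dien-12,6α-olide | C=C1/C2=C/C[C@@](C)(OC(C)=O)C(=O)CC[C@@]3(C)O[C@@H]3[C@H]2OC1=O | intermediate
19 | 10α-acetoxy-4α,5β:7α,8α-diepoxy-1-oxogermacr-11(13)-en-12,6α-olide | C=C1[C@@]23O[C@H]3C[C@@](C)(OC(C)=O)C(=O)CC[C@@]4(C)O[C@@H]4[C@H]2OC1=O | intermediate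
20 | 10α,13-diacetoxy-4α,5β-epoxy-8α-hydroxy-1-oxogermacr-7(11)-en-12,6α-olide | O[C@H]1C[C@@](C)(OC(C)=O)C(=O)CC[C@@]2(C)O[C@@H]2[C@H]2OC(=O)C(COC(C)=O)=C12 | intermediate
21 | angelic acid, (Z)-2-methylbut-2-enoic acid | C/C=C(/C)C(=O)O | starting material
22 | angelic 2,4,6-trichlorobenzoic anhydride (not isolated) | C/C=C(/C)C(=O)OC(=O)c1c(Cl)cc(Cl)cc1Cl | intermediate
23 | (4R,5R,6S,8S,10R)-10α,13-diacetoxy-8α-angeloyloxy-4α,5β-epoxy-1-oxogermacr-7(11)-en-12,6α-olide | C/C=C(/C)C(=O)O[C@H]1C[C@@](C)(OC(C)=O)C(=O)CC[C@@]2(C)O[C@@H]2[C@H]2OC(=O)C(COC(C)=O)=C12 | target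

## Step count and risk

Total step count: 18. Longest linear sequence: 18 steps, from 1 to 23; angelic acid 21 is used as purchased.

**Step 5 (key step).** The likely failures are incomplete conversion at the photostationary state, secondary photochemistry of the triene on over-irradiation, thermal reclosure of 7 to a cis-fused diene while the reduction is running, and competing reduction of the ring-A olefin of unchanged 6. The fallback changes the trap from reduction to oxidation and sets out from 6. The cold photolysate is treated at −78 °C with stoichiometric OsO4·TMEDA, which should osmylate the electron-rich C1=C10 terminus, destroy the hexatriene and with it the electrocyclic pathway. This gives (2Z,4E)-1β,10α-dihydroxygermacra-2,4-dien-12,6α-olide F1. The now isolated Z-olefin of F1 can be reduced with diimide at room temperature to 1β,10α-dihydroxygermacr-4E-en-12,6α-olide F2. Protection with 2,2-dimethoxypropane gives the 1,10-acetonide F3, and selenenylation as in step 6 gives the 11α-phenylselanyl acetonide F4. Oxidative elimination as in step 7 gives the α-methylene lactone acetonide F5, and mild aqueous acetic acid returns the route to 11.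

**Step 16.** The likely failure is poor or reversed facial selectivity in the epoxidation of C7=C8, because the fold of the ten-membered ring around C8–C10 is argued rather than known. The fallback uses the other diastereomer instead of fighting for the α-face, and sets out from 18. β-Face epoxidation would give the 7β,8β-epoxide F14, and the opening of step 17 would give the 8β-hydroxy epimer of 20, F15. A Mitsunobu esterification of F15 with 21 (PPh3, diisopropyl azodicarboxylate) inverts C8 and arrives directly at 23. A mixture of F15 and 20 can therefore be separated and each epimer converged on the target by the matching acylation.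

**Step 15.** The likely failures are β-hydrogen loss from C6 instead of C8, palladium hydride isomerisation of the cross-conjugated diene into the linearly conjugated 7(11),8-dienolide, dimerisation of the electron-poor diene, and slow epimerisation at C6 by the amine. The fallback avoids the free dienolide and uses an electron-rich dienol ether, setting out from 17. Lipase-mediated ethanolysis (Candida antarctica lipase B, EtOH) should remove only the primary acetate and give the 13-hydroxy butenolide F9, and MnO2 oxidises it to the 13-aldehyde F10. Soft enolisation (TBSOTf, Et3N) should remove a proton from C8, the γ-carbon cis to the formyl group, and give the silyl dienol ether F11. A vinylogous Rubottom oxidation with DMDO gives the 8α-hydroxy-13-aldehyde F12, and NaBH(OAc)3 reduces the aldehyde but not the hindered C1 ketone, giving the 8α,13-diol F13. Acetylation of the primary hydroxyl (AcCl, 2,4,6-collidine, −78 °C) returns the route to 20.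

**Step 8.** The likely failure is loss of chemoselectivity, with the conjugated methylene or C4=C5 dihydroxylated alongside C1=C10. The fallback masks the α-methylene lactone and sets out from 10. Conjugate addition of dimethylamine gives the 13-dimethylamino-11βH adduct F6, and osmylation under the conditions of step 8 then has only the deactivated C4=C5 as competitor and gives the amino diol F7. Quaternisation with MeI gives the methiodide F8, and aqueous NaHCO3 triggers the retro-conjugate elimination that returns the route to 11.

## Further compounds

F1 | step 5 | (2Z,4E)-1β,10α-dihydroxygermacra-2,4-dien-12,6α-olide | C[C@H]1[C@@H]2CC[C@@](C)(O)[C@H](O)/C=C\C(C)=C\[C@H]2OC1=O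
F2 | step 5 | 1β,10α-dihydroxygermacr-4E-en-12,6α-olide | C[C@H]1[C@@H]2CC[C@@](C)(O)[C@H](O)CC/C(C)=C/[C@H]2OC1=O
F3 | step 5 | 1β,10α-isopropylidenedioxygermacr-4E-en-12,6α-olide | C[C@H]1[C@@H]2CC[C@@]3(C)OC(C)(C)O[C@@H]3CC/C(C)=C/[C@H]2OC1=O
F4 | step 5 | 11α-(phenylselanyl)-1β,10α-isopropylidenedioxygermacr-4E-en-12,6α-olide | C[C@]1([Se]c4ccccc4)[C@@H]2CC[C@@]3(C)OC(C)(C)O[C@@H]3CC/C(C)=C/[C@H]2OC1=O
F5 | step 5 | 1β,10α-isopropylidenedioxygermacra-4E,11(13)-dien-12,6α-olide | C=C1[C@@H]2CC[C@@]3(C)OC(C)(C)O[C@@H]3CC/C(C)=C/[C@H]2OC1=O
F6 | step 8 | 13-(dimethylamino)-11βH-germacra-1(10)E,4E-dien-12,6α-olide | CN(C)C[C@H]1[C@@H]2CC/C(C)=C/CC/C(C)=C/[C@H]2OC1=O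
F7 | step 8 | 13-(dimethylamino)-1β,10α-dihydroxy-11βH-germacr-4E-en-12,6α-olide | CN(C)C[C@H]1[C@@H]2CC[C@@](C)(O)[C@H](O)CC/C(C)=C/[C@H]2OC1=O
F8 | step 8 | 13-(trimethylammonio)-1β,10α-dihydroxy-11βH-germacr-4E-en-12,6α-olide iodide | C[N+](C)(C)C[C@H]1[C@@H]2CC[C@@](C)(O)[C@H](O)CC/C(C)=C/[C@H]2OC1=O.[I-]
F9 | step 15 | 10α-acetoxy-4α,5β-epoxy-13-hydroxy-1-oxogermacr-7(11)-en-12,6α-olide | OCC1=C2CC[C@@](C)(OC(C)=O)C(=O)CC[C@@]3(C)O[C@@H]3[C@H]2OC1=O
F10 | step 15 | 10α-acetoxy-4α,5β-epoxy-1,13-dioxogermacr-7(11)-en-12,6α-olide | O=CC1=C2CC[C@@](C)(OC(C)=O)C(=O)CC[C@@]3(C)O[C@@H]3[C@H]2OC1=O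
F11 | step 15 | 10α-acetoxy-13-(tert-butyldimethylsilyloxy)-4α,5β-epoxy-1-oxogermacra-7Z,11(13)-dien-12,6α-olide | CC(C)(C)[Si](C)(C)O/C=C1/C2=C/C[C@@](C)(OC(C)=O)C(=O)CC[C@@]3(C)O[C@@H]3[C@H]2OC1=O
F12 | step 15 | 10α-acetoxy-4α,5β-epoxy-8α-hydroxy-1,13-dioxogermacr-7(11)-en-12,6α-olide | O=CC1=C2[C@@H](O)C[C@@](C)(OC(C)=O)C(=O)CC[C@@]3(C)O[C@@H]3[C@H]2OC1=O
F13 | step 15 | 10α-acetoxy-4α,5β-epoxy-8α,13-dihydroxy-1-oxogermacr-7(11)-en-12,6α-olide | OCC1=C2[C@@H](O)C[C@@](C)(OC(C)=O)C(=O)CC[C@@]3(C)O[C@@H]3[C@H]2OC1=O
F14 | step 16 | 10α-acetoxy-4α,5β:7β,8β-diepoxy-1-oxogermacr-11(13)-en-12,6α-olide | C=C1[C@]23O[C@@H]3C[C@@](C)(OC(C)=O)C(=O)CC[C@@]4(C)O[C@@H]4[C@H]2OC1=O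
F15 | step 16 | 10α,13-diacetoxy-4α,5β-epoxy-8β-hydroxy-1-oxogermacr-7(11)-en-12,6α-olide | O[C@@H]1C[C@@](C)(OC(C)=O)C(=O)CC[C@@]2(C)O[C@@H]2[C@H]2OC(=O)C(COC(C)=O)=C12
A1 | alternative 1 | open-chain trans-epoxide carrying all carbons of the core | COc1ccc(COCC[C@@](C)(OCOC)C2(OCCO2)CC[C@@]3(C)O[C@@H]3[C@@H](O[Si](C)(C)C(C)(C)C)/C(I)=C(/CO[Si](C)(C)C(C)(C)C)C(=O)OC)cc1
A2 | alternative 1 | C8–C3 Grignard reagent with C10 methoxymethyl ether and C1 dioxolane | COc1ccc(COCC[C@@](C)(OCOC)C2(OCCO2)CC[Mg]Br)cc1
A3 | alternative 1 | α-chloro methyl ketone with C6 silyl ether and iodo-acrylate | CC(=O)[C@@H](Cl)[C@@H](O[Si](C)(C)C(C)(C)C)/C(I)=C(/CO[Si](C)(C)C(C)(C)C)C(=O)OC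
A4 | alternative 2 | 4,5-deoxy target with E-C4=C5 olefin | C/C=C(/C)C(=O)O[C@H]1C[C@@](C)(OC(C)=O)C(=O)CC/C(C)=C/[C@H]2OC(=O)C(COC(C)=O)=C12
A5 | alternative 2 | acyclic C5 alkenyl iodide with C6 aldehyde and cis methyl ester | C/C=C(/C)C(=O)O[C@@H](C[C@@](C)(OC(C)=O)C(=O)CC/C(C)=C/I)/C(C=O)=C(\COC(C)=O)C(=O)OC
A6 | alternative 3 | ten-membered C6 carbinol with C7 1-(silyloxymethyl)vinyl group | COc3ccc(CO[C@H]1C[C@@](C)(OCOC)C2(OCCO2)CC/C(C)=C/[C@@H](O)[C@@H]1C(=C)CO[Si](C)(C)C(C)(C)C)cc3
A7 | alternative 3 | thirteen-membered cyclic allylic ether with C6 tributylstannyl group | CCCC[Sn](CCCC)(CCCC)[C@H]1OC/C(CO[Si](C)(C)C(C)(C)C)=C/[C@@H](OCc2ccc(OC)cc2)C[C@@](C)(OCOC)C3(OCCO3)CC/C(C)=C/1
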